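The charge of substrate in this flask is smaller than the charge of reagent in the second phase. So if each product takes one reagent and the reagent goes nowhere else, the substrate should be used up first. We put that comparison to the flask.

- delta: substrate 0.40 M; reagent in the second phase 1 M; the very flask that is asked about, followed so far
- flask: substrate 0.40 M; reagent in the second phase 1.00 M; time 15 h; volume of the second phase over the first 0.50

delta run (percent of the substrate charged)

| time / h | product / % | substrate / % |
|---|---|---|
| 0.417 | 0 | 99 |
| 1.00 | 7 | 100 |
| 2.00 | 12 | 88 |
| 3.00 | 18 | 80 |
| 5.00 | 30 | 69 |

(each reading ± 2 percentage points)

- in the second phase: reagent in the second phase; everything else is in the first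
- charges count per volume of the first phase; a concentration in a rate is the amount of a species over the volume of its own phase; every rate counts per litre of the first phase
- the earlier runs hold the two phases in the same ratio of volumes as the flask asked about

- how much product there is at 15 h, in percent of the substrate charged
- part of the substrate charged that has reacted at 15 h

We climb the time scales from short to long. The readings stop at 5.00 h, with 30% product and 69% substrate, so no third holder of substrate shows yet. The average pace up to that reading is 0.0240 M h⁻¹, a reading with the scatter of its product value. Held to the asked 15 h, that pace gives 90.0% product. The next rung is the substrate clock: at that pace the substrate charge lasts 16.7 h, later than the asked time. The top rung is the reagent clock: at that pace, with one reagent per product, the reagent charge lasts 41.7 h, longer than the substrate clock.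

Dividing the two clocks removes the pace and leaves 40.0%. This is the needed share, the part of the reagent charge that has to end as product for the substrate to be used up, with one reagent per product; it is a needed selectivity. The readings do not show the reagent, so the share it really delivers is unread.

The forecast gives 68% product and 70% reacted, and holds that “the upper side stays open”.

The flask gives 48.4% product, with 48.4% reacted.

    reagent in the reaction phase ⇌ reagent in the second phase, rate k1*([reagent in the reaction phase] - [reagent in the second phase]/K1) per volume of the first phase (partition coefficient = 2.12, kL = 0.196 h⁻¹)
    substrate + reagent in the reaction phase → product (k = 0.989 M⁻¹ h⁻¹)
    reagent in the reaction phase → decomposed reagent (k = 1.05 h⁻¹)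

At 15.0 h this flask has 9.16% of its reagent charge left in the second phase and 0.0131 M of reagent in the reaction phase, and 0.702 M of decomposed reagent stands beside 0.193 M of product. Product so far accounts for 19.3% of the reagent charge, smaller than the needed share of 40.0%. The flask left until 40.0 h has 0.183% of its reagent charge left in the second phase. Its product accounts for 21.0% of the reagent charge, smaller than 40.0%, and it holds 52.4% product.

The runs are calculated from invented constants.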